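# Synthesis proposal for CNP0197754.1 (compound 23) by a silicon-directed Nazarov cyclisation

## Analysis of the target

Compound 23 is a daucane-type sesquiterpenoid ester built on a trans-fused hydroazulene (bicyclo[5.3.0]decane). The five-membered ring is C1, C2, C3, C3a, C8a and the seven-membered ring is C3a, C4, C5, C6, C7, C8, C8a. There are six stereocentres: C3 (tertiary carbinol with the isopropyl group, R), C3a (fusion CH, S), C4 (carbon of the 4-hydroxybenzoate, S), C6 (tertiary carbinol with a methyl group, S), C7 (secondary carbinol, S) and the quaternary, methyl-bearing C8a (R). With the face of the C8a methyl group called β, H-3a is α (trans fusion), the C3 hydroxyl is β, the C4 acyloxy group is α and syn to H-3a, the C6 hydroxyl is β and the C7 hydroxyl is α, so C6/C7 is a trans-diol. Sensitive points are the two tertiary alcohols (dehydration), the aryl ester between hydroxyl groups (saponification, acyl shift) and the free phenol. In any C3 ketone precursor the C3a hydrogen is α to the carbonyl and β to the C4 oxygen, so epimerisation and β-elimination must be watched. The synthesis is hard because a quaternary carbon sits next to the fusion CH of a flexible trans-fused 5–7 system, three of the six stereocentres are fully substituted, and four oxygens of the same oxidation level must be told apart. The plan rests on one feature: the five-membered ring has its only oxygen at C3, next to the fusion carbon C3a. C3 can therefore be the carbonyl of a cross-conjugated dienone C1=C2–C3(=O)–C3a=C8a, whose ends C1 and C8a close the five-membered ring and create the quaternary carbon in one step.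

## Retrosynthetic reasoning

23 from 22. The phenol is carried as a benzyl ether. Cutting the O–benzyl bond last is safe because no alkene is left at that stage, and it keeps a free phenol out of the acylation and the acid step.

22 from 21. The C6–OH bond is cut and traced to an epoxide across C6/C7 on the α face. Opening at the tertiary C6 with inversion gives the β hydroxyl at C6 and leaves the α oxygen at C7 untouched, which is exactly the trans-diol of 23. A syn dihydroxylation could not give this pattern.

21 from 19 and 20. The ester C–O bond is cut. In 19 the C4 hydroxyl is the only secondary alcohol, so acylation with 20 needs no protecting group. Acylation is placed before the epoxide is opened because opening first would create a second secondary alcohol at C7.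

19 from 18. The epoxide is traced to the C6=C7 alkene. The free homoallylic C4 hydroxyl of 18 is on the α face and can deliver the oxidant to that face, which is also the one remote from the angular methyl group.

18 from 17 from 16. After removal of the silyl group, the C3–isopropyl bond is cut to ketone 16. The forward addition must come from the α face. In the trans-fused ketone that face carries only H-3a, whereas the β face carries the angular methyl group and the C4 carbon with its silyloxy group.

16 from 15. The C1–C2 single bond is traced to the enone alkene of 15, which is the residue of the ring-forming step. It is removed by conjugate reduction before the isopropyl addition, so that no tertiary allylic alcohol has to be handled.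

15 from 13. The C1–C8a bond is cut, which opens the five-membered ring to dienone 13. The forward reaction is a 4π electrocyclisation that must make a quaternary carbon, fix the alkene at C1=C2 and set C8a and C3a relative to C4. The β-trimethylsilyl group on the vinyl arm settles the alkene position. The C4 silyloxy stereocentre must settle the sense of ring closure. A Lewis acid that binds only the ketone would let allylic strain turn the silyloxy group out of the plane and probably give the wrong C8a epimer. The plan therefore uses an aluminium Lewis acid that chelates the ketone and the silyloxy oxygen. This is the repair on which the stereochemical argument depends.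

13 from 12 from 7 and 10. The C3–C3a bond is cut to a cycloheptadienyl anion equivalent and an α,β-unsaturated aldehyde. Vinyl bromide 7 gives vinyllithium 11, which adds to 10, and the carbinol 12 is oxidised. The bromine sits exactly at the carbon that must become C3a.

10 from 9 from 8. The silylated enal comes from the silylated propargylic alcohol by trans-selective reduction of the alkyne and oxidation of the allylic alcohol.

7 from 6 from 5. The silyl ether is cut to alcohol 6, and 6 to ketone 5. An enantioselective reduction of 5 sets C4. This is the only stereocentre made by a chiral reagent, and all others are relayed from it.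

5 from 4 from 2 and 3 from 1. The seven-membered ring is traced to a six-membered one. The carbene from 3 adds to the enol ether alkene of Birch diene 2, and opening of cyclopropane 4 inserts that carbon as the bromine-bearing C3a between the future C4 carbonyl and the methyl-bearing C8a. All ring carbons, both methyl groups and the C6=C7 alkene of 23 are thus already present in anisole 1.

## Alternatives that were turned down

Alternative 1: The C8–C8a bond is cut and the seven-membered ring is made by a Claisen-type ring expansion. In the forward step a thermal [3,3] shift breaks a C4–O bond of a five-membered cyclic enol ether and joins C8 to C8a, giving cycloheptenone A1 with the quaternary carbon in place.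
- For it: the shift is concerted, so the configuration at C4 of the substrate is passed to C8a through an ordered transition state. This is more predictable than the sense of rotation in a Nazarov closure. A1 also already holds the tertiary oxygen at C6 and a carbonyl at C7, so no epoxide chemistry would be needed. On both points this route is stronger than the chosen one.
- Against it: A1 has a C3a=C4 alkene, so both the C4 oxygen and the C3a hydrogen must still be introduced by a regio- and face-selective hydroboration. The C7 ketone must be reduced to the α alcohol beside a fully substituted carbon. The substrate of the shift needs two stereocentres (C4 and the quaternary C6) made independently before the enol ether can be formed.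
- Comparison: counting these operations, the route is clearly longer. The chosen strategy offers a nine-operation path from an aromatic ether to the key-step substrate, one catalytic asymmetric step, and C3 and C4 at the correct oxidation level directly after ring formation.

Alternative 2: C3a–C8a and C7–C8 are cut together. In the forward step base turns a furan-derived acyloxypyranone into a 3-oxidopyrylium, which adds across a tethered 1,1-disubstituted alkene in a (5+2) cycloaddition to give the oxa-bridged hydroazulenone A2.
- For it: two C–C bonds, both rings and three stereocentres form at once, and the C3 carbinol with its isopropyl group is already present. In bond-forming efficiency this is stronger than the chosen closure, which makes one bond and one ring.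
- Against it: in A2 C3a is a fully substituted ether carbon, whereas 23 needs a hydrogen there, trans to the methyl group. The bridge must be cleaved reductively at C3a and the resulting enolate protonated on the correct face. This is the same C3a problem as in the chosen route, but without a chelate to guide it. The tertiary C3 carbinol must be made enantiopure at the very start and is then the only source of facial control, through a flexible tether. The 1,1-disubstituted alkene is a reluctant 2π partner. The C4 ketone and the C5=C6 enone still need stereoselective reduction and hydration.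
- Comparison: the chosen strategy sets C3 last, under control of the finished bicycle, and needs no correction of oxidation state at C3a.

Alternative 3: C3–C3a and C8–C8a are cut, which unravels the hydroazulene to a monocyclic bisabolane-type keto diene. In the forward step an acid activates the isopropyl ketone, the exocyclic tetrasubstituted alkene attacks it (Prins closure to a spiro cation), a ring methylene shifts to expand six to seven, and proton loss gives dienol A3.
- For it: it is by far the shortest route, biomimetic and free of protecting groups. A3 already has both rings, the quaternary carbon and the C3 carbinol. In step economy it is clearly stronger than the chosen route.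
- Against it: three cationic events must each take one course out of several (early proton loss, competing alkyl or hydride shifts, ionisation of the new tertiary alcohol). The relative configuration of C3 and C8a and the absolute sense would depend on a chiral acid for which this cascade is not an established reaction. A3 lacks the C4 oxygen, which would have to come from hydroboration of C3a=C4 in the presence of the equally trisubstituted C6=C7 alkene.
- Comparison: the chosen strategy is longer, but every step is a known reaction type and the stereochemistry is relayed stepwise from one carbinol centre.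

Key step: step 10

Remark on the chemistry: the labels C1 to C8a of the hydroazulene core of 23 are used for the corresponding carbons of every intermediate; α is the face opposite to the C8a methyl group and β the face that carries it.

## Route

Step 1
Reactants: 1 2,5-dimethylanisole
Product: 2 1-methoxy-2,5-dimethylcyclohexa-1,4-diene
Conditions: Li, NH3(l), THF, t-BuOH, −78 to −33 °C; then H2O
Reagents that add atoms: none
Why: Birch reduction; the methoxy- and methyl-bearing carbons stay sp2, so the two unsubstituted para-related positions are reduced and the skipped diene with the enol ether alkene results.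

Step 2
Reactants: 2 1-methoxy-2,5-dimethylcyclohexa-1,4-diene; 3 bromoform
Product: 4 7,7-dibromo-1-methoxy-3,6-dimethylbicyclo[4.1.0]hept-3-ene (racemic)
Conditions: KOt-Bu, pentane, −20 to 0 °C
Reagents that add atoms: none
Why: Dihalocarbene cyclopropanation; the electrophilic carbene adds to the tetrasubstituted enol ether alkene much faster than to the trisubstituted alkene, and the two new centres are lost again in step 3.

Step 3
Reactants: 4 7,7-dibromo-1-methoxy-3,6-dimethylbicyclo[4.1.0]hept-3-ene
Product: 5 2-bromo-3,6-dimethylcyclohepta-2,5-dien-1-one
Conditions: AgNO3, NaHCO3, acetone/H2O, 0 °C to rt, dark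
Reagents that add atoms: water, O
Why: Silver-assisted disrotatory ring opening of an alkoxy gem-dibromocyclopropane (one-carbon ring expansion); the methoxy group stabilises the allyl cation as an oxocarbenium ion, which water hydrolyses to the ketone, and the buffer keeps the skipped diene from moving into conjugation.

Step 4
Reactants: 5 2-bromo-3,6-dimethylcyclohepta-2,5-dien-1-one
Product: 6 (1S)-2-bromo-3,6-dimethylcyclohepta-2,5-dien-1-ol
Conditions: (R)-2-methyl-CBS-oxazaborolidine (15 mol %), catecholborane, toluene, −78 °C
Reagents that add atoms: none
Why: Corey–Bakshi–Shibata reduction; the α-bromoalkenyl arm acts as the large group and the CH2 arm as the small one, so the R catalyst delivers hydride to the face that gives the 1S alcohol (the future C4), and catecholborane at low temperature leaves the isolated alkene alone.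

Step 5
Reactants: 6 (1S)-2-bromo-3,6-dimethylcyclohepta-2,5-dien-1-ol
Product: 7 [(1S)-2-bromo-3,6-dimethylcyclohepta-2,5-dien-1-yl]oxy(tert-butyl)dimethylsilane
Conditions: TBSCl, imidazole, DMF, rt
Reagents that add atoms: tert-butyldimethylsilyl chloride, CC(C)(C)[Si](C)(C)Cl
Why: Standard silylation of a secondary alcohol; the silyl ether survives the organolithium step and is the oxygen that later binds aluminium.

Step 6
Reactants: 8 3-(trimethylsilyl)prop-2-yn-1-ol
Product: 9 (E)-3-(trimethylsilyl)prop-2-en-1-ol
Conditions: NaAlH2(OCH2CH2OMe)2, Et2O, 0 °C to rt; then H2O
Reagents that add atoms: none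
Why: Alkoxide-directed trans-hydroalumination of a propargylic alcohol followed by protonolysis gives the E vinylsilane only.

Step 7
Reactants: 9 (E)-3-(trimethylsilyl)prop-2-en-1-ol
Product: 10 (E)-3-(trimethylsilyl)prop-2-enal
Conditions: MnO2 (activated), CH2Cl2, rt
Reagents that add atoms: none
Why: Manganese dioxide oxidation of a primary allylic alcohol; neutral conditions preserve the alkene geometry and the C–Si bond.

Step 8
Reactants: 7 [(1S)-2-bromo-3,6-dimethylcyclohepta-2,5-dien-1-yl]oxy(tert-butyl)dimethylsilane; 10 (E)-3-(trimethylsilyl)prop-2-enal
Product: 12 (E)-1-[(7S)-7-(tert-butyldimethylsilyloxy)-2,5-dimethylcyclohepta-1,4-dien-1-yl]-3-(trimethylsilyl)prop-2-en-1-ol (both carbinol epimers), via vinyllithium 11 (not isolated)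
Conditions: t-BuLi (2.1 equiv), THF, −78 °C; then 10, −78 °C; H2O
Reagents that add atoms: none
Why: Bromine–lithium exchange followed by 1,2-addition of the alkenyllithium to the enal; the new carbinol centre is not controlled and is removed in step 9, and the low temperature prevents proton transfer from the doubly allylic C8 and silyl migration.

Step 9
Reactants: 12 (E)-1-[(7S)-7-(tert-butyldimethylsilyloxy)-2,5-dimethylcyclohepta-1,4-dien-1-yl]-3-(trimethylsilyl)prop-2-en-1-ol
Product: 13 (E)-1-[(7S)-7-(tert-butyldimethylsilyloxy)-2,5-dimethylcyclohepta-1,4-dien-1-yl]-3-(trimethylsilyl)prop-2-en-1-one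
Conditions: MnO2 (activated), CH2Cl2, rt
Reagents that add atoms: none
Why: Manganese dioxide oxidation of a doubly allylic alcohol to the cross-conjugated dienone; both silyl groups and the skipped diene are inert under these neutral conditions.

Step 10
Reactants: 13 (E)-1-[(7S)-7-(tert-butyldimethylsilyloxy)-2,5-dimethylcyclohepta-1,4-dien-1-yl]-3-(trimethylsilyl)prop-2-en-1-one
Product: 15 (3aS,4S,8aS)-4-(tert-butyldimethylsilyloxy)-6,8a-dimethyl-3a,4,5,8-tetrahydroazulen-3(8aH)-one, via aluminium dienolate 14 (not isolated)
Conditions: MeAlCl2 (2.2 equiv), CH2Cl2, −78 to −30 °C; MeOH, −78 °C, then aq. potassium sodium tartrate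
Reagents that add atoms: none
Why: MeAlCl2 binds the ketone oxygen and, as a bidentate cationic aluminium centre, also the C4 silyloxy oxygen; this holds the dienone in the U-shaped form and turns it into a 3-oxidopentadienyl cation, conrotatory 4π electrocyclisation joins C1 to C8a, and the β-silyl group stabilises the oxyallyl cation and leaves from C1, so the alkene is fixed at C1=C2 and dienolate 14 remains. The closest known reaction type is the silicon-directed Nazarov cyclisation of β-silylvinyl cycloalkenyl ketones, combined with the known ability of alkylaluminium chlorides to chelate β-silyloxy carbonyl compounds. The five-membered ring closes by electrocyclisation of the pentadienyl cation and not by an exo or endo attack on a π bond, and the tetrasubstituted C3a=C8a alkene is the electron-rich arm that lets a quaternary terminus form. C8a is controlled by C4: with the C4–O bond held in the plane of the chelate, the S configuration puts C5 below that plane, C8 can rotate only to the same side if the seven-membered ring is to stay unstrained, and the methyl group therefore turns to the opposite face (8aS in 15). C3a is set when 14 is protonated on the face opposite to the angular methyl group, which keeps the chelate intact and gives the trans fusion, whereas protonation on the methyl face would force the silyloxy group into the concave side of a cis-fused bicycle; the same isomer is the one favoured at equilibrium, since C3a is α to the ketone. The step needs three selectivities: the alkene position (secured by silicon), the sense of conrotation (secured by the C4 chelate), and no β-elimination of the silyloxy group (its C–O bond lies in the enolate plane, orthogonal to the π system); the remote C6=C7 alkene does not react at this temperature.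

Step 11
Reactants: 15 (3aS,4S,8aS)-4-(tert-butyldimethylsilyloxy)-6,8a-dimethyl-3a,4,5,8-tetrahydroazulen-3(8aH)-one
Product: 16 (3aS,4S,8aR)-4-(tert-butyldimethylsilyloxy)-6,8a-dimethyl-1,2,3a,4,5,8-hexahydroazulen-3(8aH)-one
Conditions: [(Ph3P)CuH]6 (5 mol %), (EtO)2MeSiH, t-BuOH, toluene, rt
Reagents that add atoms: none
Why: Copper hydride conjugate reduction; hydride adds only to C1 of the enone, the enolate formed is the C2=C3 one so C3a is never enolised, and the isolated C6=C7 alkene is untouched (the change of the C8a descriptor from S to R is only a change of CIP priority).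

Step 12
Reactants: 16 (3aS,4S,8aR)-4-(tert-butyldimethylsilyloxy)-6,8a-dimethyl-1,2,3a,4,5,8-hexahydroazulen-3(8aH)-one
Product: 17 (3R,3aS,4S,8aR)-4-(tert-butyldimethylsilyloxy)-6,8a-dimethyl-3-(propan-2-yl)-1,2,3,3a,4,5,8,8a-octahydroazulen-3-ol
Conditions: CeCl3 (anhydrous), i-PrLi, THF, −78 °C; then 16; H2O
Reagents that add atoms: isopropyllithium, [Li]C(C)C
Why: Organocerium 1,2-addition, which is only weakly basic and so avoids enolisation toward C3a and β-hydride reduction; in the trans-fused ketone the β face of the carbonyl is screened by the angular methyl group and by C4 with its silyloxy group, while the α face carries only H-3a, so isopropyl enters α and the hydroxyl ends cis to the methyl group (3R).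

Step 13
Reactants: 17 (3R,3aS,4S,8aR)-4-(tert-butyldimethylsilyloxy)-6,8a-dimethyl-3-(propan-2-yl)-1,2,3,3a,4,5,8,8a-octahydroazulen-3-ol
Product: 18 (3R,3aS,4S,8aR)-6,8a-dimethyl-3-(propan-2-yl)-1,2,3,3a,4,5,8,8a-octahydroazulene-3,4-diol
Conditions: Bu4NF, THF, rt to 40 °C
Reagents that add atoms: none
Why: Fluoride cleavage of the silyl ether; with no carbonyl left, the basic fluoride cannot cause retro-aldol cleavage or epimerisation.

Step 14
Reactants: 18 (3R,3aS,4S,8aR)-6,8a-dimethyl-3-(propan-2-yl)-1,2,3,3a,4,5,8,8a-octahydroazulene-3,4-diol
Product: 19 (3R,3aS,4S,6R,7S,8aR)-6,7-epoxy-6,8a-dimethyl-3-(propan-2-yl)decahydroazulene-3,4-diol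
Conditions: VO(acac)2 (5 mol %), t-BuOOH, CH2Cl2, 0 °C to rt
Reagents that add atoms: tert-butyl hydroperoxide, CC(C)(C)OO
Why: Vanadium-catalysed hydroxyl-directed epoxidation; the vanadium alkoxide of the homoallylic C4 hydroxyl delivers oxygen to the α face of C6=C7, the face that carries that hydroxyl and is remote from the angular methyl group, giving the 6R,7S epoxide.

Step 15
Reactants: 19 (3R,3aS,4S,6R,7S,8aR)-6,7-epoxy-6,8a-dimethyl-3-(propan-2-yl)decahydroazulene-3,4-diol; 20 4-(benzyloxy)benzoyl chloride
Product: 21 (3R,3aS,4S,6R,7S,8aR)-6,7-epoxy-3-hydroxy-6,8a-dimethyl-3-(propan-2-yl)decahydroazulen-4-yl 4-(benzyloxy)benzoate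
Conditions: Et3N, DMAP, CH2Cl2, 0 °C to rt
Reagents that add atoms: none
Why: DMAP-catalysed acylation of the only secondary hydroxyl; the tertiary C3 hydroxyl does not react, the C4–O bond is not touched so its configuration is kept, and the basic medium leaves the epoxide intact.

Step 16
Reactants: 21 (3R,3aS,4S,6R,7S,8aR)-6,7-epoxy-3-hydroxy-6,8a-dimethyl-3-(propan-2-yl)decahydroazulen-4-yl 4-(benzyloxy)benzoate
Product: 22 (3R,3aS,4S,6S,7S,8aR)-3,6,7-trihydroxy-6,8a-dimethyl-3-(propan-2-yl)decahydroazulen-4-yl 4-(benzyloxy)benzoate
Conditions: HClO4 (cat.), THF/H2O 3:1, 0 °C to rt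
Reagents that add atoms: water, O
Why: Acid-catalysed epoxide hydrolysis; water opens the protonated epoxide at the tertiary C6 with inversion while the C7–O bond is kept, which gives the β hydroxyl at C6 and the α hydroxyl at C7 (6S,7S trans-diol); dilute acid, low temperature and a large excess of water favour capture by water over proton loss or attack by the C3 hydroxyl.

Step 17
Reactants: 22 (3R,3aS,4S,6S,7S,8aR)-3,6,7-trihydroxy-6,8a-dimethyl-3-(propan-2-yl)decahydroazulen-4-yl 4-(benzyloxy)benzoate
Product: 23 (3R,3aS,4S,6S,7S,8aR)-3,6,7-trihydroxy-6,8a-dimethyl-3-(propan-2-yl)decahydroazulen-4-yl 4-hydroxybenzoate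
Conditions: H2 (1 atm), Pd/C, EtOAc, rt
Reagents that add atoms: none
Why: Hydrogenolysis of the aryl benzyl ether; the molecule has no alkene left, and the alkyl benzoate and the tertiary alcohols are stable under these neutral conditions.

## Compound list

1 | 2,5-dimethylanisole | COc1cc(C)ccc1C | starting material
2 | 1-methoxy-2,5-dimethylcyclohexa-1,4-diene | COC1=C(C)CC=C(C)C1 | intermediate
3 | bromoform | BrC(Br)Br | starting material
4 | 7,7-dibromo-1-methoxy-3,6-dimethylbicyclo[4.1.0]hept-3-ene (racemic; relative configuration shown) | CO[C@]12CC(C)=CC[C@@]1(C)C2(Br)Br | intermediate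
5 | 2-bromo-3,6-dimethylcyclohepta-2,5-dien-1-one | O=C1C(Br)=C(C)CC=C(C)C1 | intermediate
6 | (1S)-2-bromo-3,6-dimethylcyclohepta-2,5-dien-1-ol | O[C@@H]1C(Br)=C(C)CC=C(C)C1 | intermediate
7 | [(1S)-2-bromo-3,6-dimethylcyclohepta-2,5-dien-1-yl]oxy(tert-butyl)dimethylsilane | CC(C)(C)[Si](C)(C)O[C@@H]1C(Br)=C(C)CC=C(C)C1 | intermediate
8 | 3-(trimethylsilyl)prop-2-yn-1-ol | C[Si](C)(C)C#CCO | starting material
9 | (E)-3-(trimethylsilyl)prop-2-en-1-ol | C[Si](C)(C)/C=C/CO | intermediate
10 | (E)-3-(trimethylsilyl)prop-2-enal | C[Si](C)(C)/C=C/C=O | intermediate
11 | [(7S)-7-(tert-butyldimethylsilyloxy)-2,5-dimethylcyclohepta-1,4-dien-1-yl]lithium | [Li]C1=C(C)CC=C(C)C[C@@H]1O[Si](C)(C)C(C)(C)C | intermediate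
12 | (E)-1-[(7S)-7-(tert-butyldimethylsilyloxy)-2,5-dimethylcyclohepta-1,4-dien-1-yl]-3-(trimethylsilyl)prop-2-en-1-ol (both carbinol epimers) | C[Si](C)(C)/C=C/C(O)C1=C(C)CC=C(C)C[C@@H]1O[Si](C)(C)C(C)(C)C | intermediate
13 | (E)-1-[(7S)-7-(tert-butyldimethylsilyloxy)-2,5-dimethylcyclohepta-1,4-dien-1-yl]-3-(trimethylsilyl)prop-2-en-1-one | C[Si](C)(C)/C=C/C(=O)C1=C(C)CC=C(C)C[C@@H]1O[Si](C)(C)C(C)(C)C | intermediate
14 | chloro(methyl)aluminium (4S,8aS)-4-(tert-butyldimethylsilyloxy)-6,8a-dimethyl-4,5,8,8a-tetrahydroazulen-3-olate | C[Al](Cl)OC1=C2[C@@H](O[Si](C)(C)C(C)(C)C)CC(C)=CC[C@@]2(C)C=C1 | intermediate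
15 | (3aS,4S,8aS)-4-(tert-butyldimethylsilyloxy)-6,8a-dimethyl-3a,4,5,8-tetrahydroazulen-3(8aH)-one | O=C1C=C[C@]2(C)CC=C(C)C[C@H](O[Si](C)(C)C(C)(C)C)[C@H]21 | intermediate
16 | (3aS,4S,8aR)-4-(tert-butyldimethylsilyloxy)-6,8a-dimethyl-1,2,3a,4,5,8-hexahydroazulen-3(8aH)-one | O=C1CC[C@]2(C)CC=C(C)C[C@H](O[Si](C)(C)C(C)(C)C)[C@H]21 | intermediate
17 | (3R,3aS,4S,8aR)-4-(tert-butyldimethylsilyloxy)-6,8a-dimethyl-3-(propan-2-yl)-1,2,3,3a,4,5,8,8a-octahydroazulen-3-ol | CC(C)[C@]1(O)CC[C@]2(C)CC=C(C)C[C@H](O[Si](C)(C)C(C)(C)C)[C@H]21 | intermediate
18 | (3R,3aS,4S,8aR)-6,8a-dimethyl-3-(propan-2-yl)-1,2,3,3a,4,5,8,8a-octahydroazulene-3,4-diol | CC(C)[C@]1(O)CC[C@]2(C)CC=C(C)C[C@H](O)[C@H]21 | intermediate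
19 | (3R,3aS,4S,6R,7S,8aR)-6,7-epoxy-6,8a-dimethyl-3-(propan-2-yl)decahydroazulene-3,4-diol | CC(C)[C@]1(O)CC[C@]2(C)C[C@@H]3O[C@]3(C)C[C@H](O)[C@H]21 | intermediate
20 | 4-(benzyloxy)benzoyl chloride | O=C(Cl)c1ccc(OCc2ccccc2)cc1 | starting material
21 | (3R,3aS,4S,6R,7S,8aR)-6,7-epoxy-3-hydroxy-6,8a-dimethyl-3-(propan-2-yl)decahydroazulen-4-yl 4-(benzyloxy)benzoate | CC(C)[C@]1(O)CC[C@]2(C)C[C@@H]3O[C@]3(C)C[C@H](OC(=O)c4ccc(OCc5ccccc5)cc4)[C@H]21 | intermediate
22 | (3R,3aS,4S,6S,7S,8aR)-3,6,7-trihydroxy-6,8a-dimethyl-3-(propan-2-yl)decahydroazulen-4-yl 4-(benzyloxy)benzoate | CC(C)[C@]1(O)CC[C@]2(C)C[C@H](O)[C@@](C)(O)C[C@H](OC(=O)c3ccc(OCc4ccccc4)cc3)[C@H]21 | intermediate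
23 | (3R,3aS,4S,6S,7S,8aR)-3,6,7-trihydroxy-6,8a-dimethyl-3-(propan-2-yl)decahydroazulen-4-yl 4-hydroxybenzoate | CC(C)[C@]1(O)CC[C@]2(C)C[C@H](O)[C@@](C)(O)C[C@H](OC(=O)c3ccc(O)cc3)[C@H]21 | target

## Step count and least certain steps

Total step count: 17. Longest linear sequence: 15 steps (steps 1 to 5 and 8 to 17, from 1); steps 6 and 7 prepare aldehyde 10.

Step 10 (key step). The most likely failure is the wrong sense of conrotation. If the silyl ether oxygen does not stay bound to aluminium, allylic strain against the complexed carbonyl turns the C4–O bond out of the dienone plane. The seven-membered ring then folds to the other side, the methyl group ends on the face of the silyloxy group, and protonation at C3a loses its guide. Promoters that bind only one oxygen, such as FeCl3 or BF3·OEt2, would be expected to behave this way, which is why they are not used. Protonation on the wrong face alone is less serious, because C3a can be equilibrated through the enol toward the trans isomer, in which the silyloxy group is equatorial; loss of the silanol by β-elimination must then be watched.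

The fallback replaces the dative chelate by a covalent one. It sets out from 13 and returns at 15. The silyl ether of 13 is cleaved (HF·pyridine, THF, 0 °C) to (E)-1-[(7S)-7-hydroxy-2,5-dimethylcyclohepta-1,4-dien-1-yl]-3-(trimethylsilyl)prop-2-en-1-one F1. Me2AlCl (1 equiv, −78 °C) converts the hydroxyl into an aluminium alkoxide that is bound to C4–O and coordinated to the ketone. MeAlCl2 then triggers the same silicon-directed closure, and work-up gives (3aS,4S,8aS)-4-hydroxy-6,8a-dimethyl-3a,4,5,8-tetrahydroazulen-3(8aH)-one F2. Silylation (TBSCl, imidazole, DMF) converts F2 into 15.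

Step 3. The most likely failure is migration of the C6=C7 alkene into conjugation with the new ketone, or loss of HBr toward a tropone, during the silver-mediated opening or on isolation. The ketone has a CH2 group that is both α to the carbonyl and allylic.

The fallback avoids isolating the ketone and changes the way C4 is set. It sets out from 4 and returns at 6. Cyclopropane 4 is opened with AgNO3 and NaHCO3 in aqueous THF at −20 °C, the silver salts are filtered off, and NaBH4 with CeCl3·7H2O in MeOH is added to the cold filtrate (Luche reduction). This gives racemic 2-bromo-3,6-dimethylcyclohepta-2,5-dien-1-ol F3. Kinetic resolution with Pseudomonas cepacia lipase and vinyl acetate acetylates the R enantiomer to (1R)-2-bromo-3,6-dimethylcyclohepta-2,5-dien-1-yl acetate F4 and leaves the S alcohol, which is 6.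

Step 12. The most likely failure is enolisation toward C3a (with risk of silanol elimination) or β-hydride reduction in place of addition, because a branched nucleophile meets a ketone flanked by a tertiary carbon. Poor facial selectivity is the second concern.

The fallback uses a smaller sp2 nucleophile without β-hydrogens. It sets out from 16 and returns at 17. Isopropenylmagnesium bromide with CeCl3 (THF, −78 °C) adds to 16 from the same α face and gives (3S,3aS,4S,8aR)-4-(tert-butyldimethylsilyloxy)-6,8a-dimethyl-3-(prop-1-en-2-yl)-1,2,3,3a,4,5,8,8a-octahydroazulen-3-ol F5. Hydrogenation with RhCl(PPh3)3 (H2, benzene) reduces only the 1,1-disubstituted alkene and not the trisubstituted C6=C7, giving 17.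

Step 14. The most likely failure is poor facial selectivity or a slow reaction. The 1,3-diol may bind vanadium as a chelate, and delivery from a homoallylic oxygen on a flexible seven-membered ring is less strict than from an allylic one.

The fallback gives up direction by the hydroxyl and relies on the angular methyl group alone. It sets out from 18 and returns at 21. Diol 18 is acylated first with 20 (Et3N, DMAP, CH2Cl2) to (3R,3aS,4S,8aR)-3-hydroxy-6,8a-dimethyl-3-(propan-2-yl)-1,2,3,3a,4,5,8,8a-octahydroazulen-4-yl 4-(benzyloxy)benzoate F6. Epoxidation of F6 with mCPBA (NaHCO3, CH2Cl2, 0 °C) from the face opposite to the methyl group then gives 21.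

## Further compounds

F1 | step 10 | (E)-1-[(7S)-7-hydroxy-2,5-dimethylcyclohepta-1,4-dien-1-yl]-3-(trimethylsilyl)prop-2-en-1-one | C[Si](C)(C)/C=C/C(=O)C1=C(C)CC=C(C)C[C@@H]1O
F2 | step 10 | (3aS,4S,8aS)-4-hydroxy-6,8a-dimethyl-3a,4,5,8-tetrahydroazulen-3(8aH)-one | O=C1C=C[C@]2(C)CC=C(C)C[C@H](O)[C@H]21
F3 | step 3 | 2-bromo-3,6-dimethylcyclohepta-2,5-dien-1-ol (racemic) | OC1C(Br)=C(C)CC=C(C)C1
F4 | step 3 | (1R)-2-bromo-3,6-dimethylcyclohepta-2,5-dien-1-yl acetate | CC(=O)O[C@H]1C(Br)=C(C)CC=C(C)C1
F5 | step 12 | (3S,3aS,4S,8aR)-4-(tert-butyldimethylsilyloxy)-6,8a-dimethyl-3-(prop-1-en-2-yl)-1,2,3,3a,4,5,8,8a-octahydroazulen-3-ol | CC(=C)[C@]1(O)CC[C@]2(C)CC=C(C)C[C@H](O[Si](C)(C)C(C)(C)C)[C@H]21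
F6 | step 14 | (3R,3aS,4S,8aR)-3-hydroxy-6,8a-dimethyl-3-(propan-2-yl)-1,2,3,3a,4,5,8,8a-octahydroazulen-4-yl 4-(benzyloxy)benzoate | CC(C)[C@]1(O)CC[C@]2(C)CC=C(C)C[C@H](OC(=O)c3ccc(OCc4ccccc4)cc3)[C@H]21
A1 | alternative 1 | 6-(benzyloxy)-3,3-(ethylenedioxy)-6,8a-dimethyl-2,3,5,6,8,8a-hexahydroazulen-7(1H)-one | O1CCOC12CC[C@]3(C)CC(=O)[C@@](C)(OCc4ccccc4)CC=C23
A2 | alternative 2 | 3a,7-epoxy-3-isopropyl-6,8a-dimethyl-3-(triethylsilyloxy)-1,2,3,7,8,8a-hexahydroazulen-4-one | CC(C)[C@]1(O[Si](CC)(CC)CC)CC[C@]2(C)C[C@@H]3O[C@]12C(=O)C=C3C
A3 | alternative 3 | 3-isopropyl-6,8a-dimethyl-1,2,3,5,8,8a-hexahydroazulen-3-ol | CC(C)[C@]1(O)CC[C@]2(C)CC=C(C)CC=C21
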